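**Plan**

1. Target: 5,7,8-trimethoxy-2-(2,3,4,5-tetramethoxyphenyl)-4H-chromen-4-one. It has no stereocentre and no hindered axis, so it is achiral and no stereocontrol is needed.
2. Retrosynthetic cuts, in order: the two O–CH3 bonds at O5 and O8, then the ring bond O1–C8a (key step), then C2–C3 (diketone assembly), then C4–C4a (ring A acylation) and C2–C1' (ring B carboxylation).
3. Enabling feature: the oxygens on C5 and C8 of ring A are para to each other, with C4a (bearing the C4 carbonyl) and C8a (bearing O1) lying between them. Ring A is therefore a masked 2-acyl-p-hydroquinone, and in its quinone state C8a is the β-carbon of both the C5=O and the C4=O enone.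
4. O1 is therefore not carried in as a phenol. It is attached to a C8a–H by anodic umpolung of ring A, and only this one CH is ortho to the side chain, so the 5,7,8 versus 5,6,7 ambiguity cannot arise.
5. Forward order: ring A from methoxyhydroquinone (C-acetylation), ring B from 1,2,3,4-tetramethoxybenzene (lithiation/CO2), union to an open 1,3-diketone, anodic closure of the pyranone ring last, then double O-methylation.

Key step: step 5

Assumption: 2-methoxyhydroquinone (1) and 1,2,3,4-tetramethoxybenzene (3) are taken as commercial. Potentials and charge in step 5 are starting values to be fixed by cyclic voltammetry.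

**Route**

Step 1
Reactants: 1 2-methoxybenzene-1,4-diol (methoxyhydroquinone)
Product: 2 1-(2,5-dihydroxy-4-methoxyphenyl)ethan-1-one
Conditions: AcOH, BF3·OEt2 (promoter), 90 °C, Ar; aq. NaOAc work-up
Reagents that add atoms: acetic acid, CC(=O)O
Why: BF3-promoted Friedel–Crafts (Fries-type) acylation of the electron-rich hydroquinone should go to the carbon para to OMe and ortho to OH, since the position between the two oxygens is hindered and the third CH is activated by one OH only.

Step 2
Reactants: 3 1,2,3,4-tetramethoxybenzene
Product: 5 2,3,4,5-tetramethoxybenzoic acid, via (2,3,4,5-tetramethoxyphenyl)lithium 4 (not isolated)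
Conditions: n-BuLi, TMEDA, THF, 0 °C; CO2, −78 °C to rt; aq. HCl
Reagents that add atoms: carbon dioxide, O=C=O
Why: directed ortho-metalation next to a methoxy group followed by carboxylation; the two ring CH positions of 3 are equivalent by symmetry, so only one aryllithium can form.

Step 3
Reactants: 5 2,3,4,5-tetramethoxybenzoic acid
Product: 6 2,3,4,5-tetramethoxybenzoyl chloride
Conditions: (COCl)2, cat. DMF, CH2Cl2, 0 °C to rt; used crude
Reagents that add atoms: oxalyl chloride, O=C(Cl)C(=O)Cl
Why: standard DMF-catalysed (Vilsmeier-type) conversion of a carboxylic acid into its chloride, which aryl methyl ethers tolerate.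

Step 4
Reactants: 2 1-(2,5-dihydroxy-4-methoxyphenyl)ethan-1-one; 6 2,3,4,5-tetramethoxybenzoyl chloride
Product: 8 1-(2,5-dihydroxy-4-methoxyphenyl)-3-(2,3,4,5-tetramethoxyphenyl)propane-1,3-dione, via trilithium enolate bis-phenolate 7 (not isolated)
Conditions: LiHMDS (4.2 equiv), THF, −78 to −10 °C; then 6, −78 °C to rt; cold aq. HCl to pH 4; Ar
Reagents that add atoms: none
Why: Claisen-type C-acylation of the lithium polyanion of an unprotected hydroxyacetophenone with an aroyl chloride (the LiHMDS variant of the Baker–Venkataraman approach), in which the enolate carbon is the most nucleophilic site and the fourth equivalent of base takes up the acidic proton of the diketone formed.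

Step 5
Reactants: 8 1-(2,5-dihydroxy-4-methoxyphenyl)-3-(2,3,4,5-tetramethoxyphenyl)propane-1,3-dione
Product: 10 5,8-dihydroxy-7-methoxy-2-(2,3,4,5-tetramethoxyphenyl)-4H-chromen-4-one, via 2-acyl-5-methoxy-1,4-benzoquinone 9 (not isolated)
Conditions: graphite anode, Pt cathode, undivided cell, controlled potential at the first anodic wave of 8 (ca. +0.5 V vs Ag/AgCl), ca. 2 F/mol, MeCN–H2O 9:1, NaOAc/AcOH buffer (pH ca. 5), LiClO4, rt, Ar
Reagents that add atoms: none
Why: Proposed new method: two-electron, two-proton anodic oxidation of the free hydroquinone of 8 should give acylquinone 9, which inverts the polarity of the ring carbon that becomes C8a; the enol oxygen on the carbon carrying ring B should then add to that carbon, which is β to both the quinone C=O and the side-chain C=O, and enolisation of the adduct restores the aromatic ring as the 5,8-hydroquinone 10. The closest known reaction types are the anodic oxidation of hydroquinones and catechols to quinones with in situ Michael addition of 1,3-dicarbonyl nucleophiles (EC sequence) and the addition of heteroatom nucleophiles at C3 of 2-acyl-1,4-benzoquinones. The pyranone ring closes by O1–C8a bond formation in a 6-endo-trig oxa-Michael mode, and no stereocentre is formed. Chemoselectivity for ring A is expected because a free hydroquinone is oxidised well below the potential of the permethylated ring B or of the diketone enol, so the potential can be held at the first wave. Site selectivity is fixed by the substrate: the side chain can reach only the one ortho CH of the quinone, and the other ortho position is a quinone carbonyl at the moment of closure, which blocks the classical dehydrative closure through that oxygen (it would give the 6-hydroxy-7-methoxy isomer) as long as the medium stays near neutral. Charge is limited to about 2 F/mol because 10 is again a hydroquinone; any quinone of 10 that forms should be returned by comproportionation with 8 or by a reductive wash on work-up.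

Step 6
Reactants: 10 5,8-dihydroxy-7-methoxy-2-(2,3,4,5-tetramethoxyphenyl)-4H-chromen-4-one
Product: 12 5,7,8-trimethoxy-2-(2,3,4,5-tetramethoxyphenyl)-4H-chromen-4-one, via 5-hydroxy-7,8-dimethoxy-2-(2,3,4,5-tetramethoxyphenyl)-4H-chromen-4-one 11 (not isolated)
Conditions: Me2SO4 (excess), K2CO3, acetone, reflux, Ar
Reagents that add atoms: dimethyl sulfate, COS(=O)(=O)OC
Why: Williamson O-methylation of both phenols (the free 8-OH first, then the hydrogen-bonded 5-OH on prolonged reflux), the classical permethylation of hydroxyflavones; nothing else in 10 reacts under these conditions.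

**Compound list**

1 | 2-methoxybenzene-1,4-diol (methoxyhydroquinone) | COc1cc(O)ccc1O | starting material
2 | 1-(2,5-dihydroxy-4-methoxyphenyl)ethan-1-one | CC(=O)c1cc(O)c(OC)cc1O | intermediate
3 | 1,2,3,4-tetramethoxybenzene | COc1ccc(OC)c(OC)c1OC | starting material
4 | (2,3,4,5-tetramethoxyphenyl)lithium | [Li]c1cc(OC)c(OC)c(OC)c1OC | intermediate
5 | 2,3,4,5-tetramethoxybenzoic acid | COc1cc(C(=O)O)c(OC)c(OC)c1OC | intermediate
6 | 2,3,4,5-tetramethoxybenzoyl chloride | COc1cc(C(Cl)=O)c(OC)c(OC)c1OC | intermediate
7 | trilithium 2-(1-oxidoethenyl)-5-methoxybenzene-1,4-diolate (trianion of 2) | [Li+].[Li+].[Li+].C=C([O-])c1cc([O-])c(OC)cc1[O-] | intermediate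
8 | 1-(2,5-dihydroxy-4-methoxyphenyl)-3-(2,3,4,5-tetramethoxyphenyl)propane-1,3-dione | COc1cc(C(=O)CC(=O)c2cc(O)c(OC)cc2O)c(OC)c(OC)c1OC | intermediate
9 | 2-methoxy-5-[3-oxo-3-(2,3,4,5-tetramethoxyphenyl)propanoyl]cyclohexa-2,5-diene-1,4-dione | COC1=CC(=O)C(C(=O)CC(=O)c2cc(OC)c(OC)c(OC)c2OC)=CC1=O | intermediate
10 | 5,8-dihydroxy-7-methoxy-2-(2,3,4,5-tetramethoxyphenyl)-4H-chromen-4-one | COc1cc(-c2cc(=O)c3c(O)cc(OC)c(O)c3o2)c(OC)c(OC)c1OC | intermediate
11 | 5-hydroxy-7,8-dimethoxy-2-(2,3,4,5-tetramethoxyphenyl)-4H-chromen-4-one | COc1cc(-c2cc(=O)c3c(O)cc(OC)c(OC)c3o2)c(OC)c(OC)c1OC | intermediate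
12 | 5,7,8-trimethoxy-2-(2,3,4,5-tetramethoxyphenyl)-4H-chromen-4-one | COc1cc(-c2cc(=O)c3c(OC)cc(OC)c(OC)c3o2)c(OC)c(OC)c1OC | target

**Step count**

Total steps: 6. Longest linear sequence: 5 steps (3 → 5 → 6 → 8 → 10 → 12; steps 2, 3, 4, 5, 6).

**Steps most likely to fail**

1. Step 5 (proposed new method). The acylquinone may be consumed by intermolecular addition of water or acetate, or by self-condensation, faster than the enol oxygen closes the ring. The product hydroquinone may also be oxidised further at the anode. Fallback with known chemistry, which brings O1 in as a phenol and closes ring C by dehydration: commercial 1,2,3,5-tetramethoxybenzene F1 would be acetylated with AcCl/AlCl3 in Et2O to 1-(2,3,4,6-tetramethoxyphenyl)ethan-1-one F2. Under the same Lewis acid, F2 should lose the methyl group of the 2-methoxy group flanked by the acetyl and the 3-methoxy group, giving 1-(2-hydroxy-3,4,6-trimethoxyphenyl)ethan-1-one F3. The site of demethylation would have to be confirmed before going on. O-acylation of F3 with acid chloride 6 (pyridine, DMAP) would give 2-acetyl-3,5,6-trimethoxyphenyl 2,3,4,5-tetramethoxybenzoate F4. Baker–Venkataraman rearrangement (KOH, pyridine, 50 °C) would give 1-(2-hydroxy-3,4,6-trimethoxyphenyl)-3-(2,3,4,5-tetramethoxyphenyl)propane-1,3-dione F5, and cyclodehydration (cat. H2SO4, AcOH, 60 °C) would give the target. This fallback sets out from 6 and comes back to the route at 12.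

2. Step 4. Acylation may occur on the unchelated 5'-phenoxide oxygen, or twice, instead of on the enolate carbon, and enolate formation may be incomplete in the presence of two phenoxides. Fallback by O-acylation and acyl migration: 2 would be treated with two equivalents of 6 (pyridine, DMAP, CH2Cl2) to give 2-acetyl-5-methoxy-1,4-phenylene bis(2,3,4,5-tetramethoxybenzoate) F6. Baker–Venkataraman O-to-C acyl shift of the ester ortho to the acetyl group (t-BuOK, THF, 0 °C to rt) would give 4-hydroxy-2-methoxy-5-[3-oxo-3-(2,3,4,5-tetramethoxyphenyl)propanoyl]phenyl 2,3,4,5-tetramethoxybenzoate F7. The remaining aryl ester would be cleaved with LiOH in THF–H2O at 0 °C under Ar. This fallback sets out from 2 and 6 and comes back at 8.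

3. Step 6. The hydroquinone dianion may autoxidise to the 5,8-quinone under base before the slow alkylation of the hydrogen-bonded 5-OH is complete. Fallback through the quinone: 10 would be oxidised on purpose (Ag2O, CH2Cl2, rt) to 7-methoxy-2-(2,3,4,5-tetramethoxyphenyl)-4H-chromene-4,5,8-trione F8. F8 would then undergo reductive methylation in a two-phase system (Na2S2O4, aq. KOH, Me2SO4, Bu4NBr, THF), so that the hydroquinone dianion is alkylated as it forms and is never exposed to air. This fallback sets out from 10 and comes back at 12.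

**Further compounds**

F1 | step 5 | 1,2,3,5-tetramethoxybenzene | COc1cc(OC)c(OC)c(OC)c1
F2 | step 5 | 1-(2,3,4,6-tetramethoxyphenyl)ethan-1-one | CC(=O)c1c(OC)cc(OC)c(OC)c1OC
F3 | step 5 | 1-(2-hydroxy-3,4,6-trimethoxyphenyl)ethan-1-one | CC(=O)c1c(OC)cc(OC)c(OC)c1O
F4 | step 5 | 2-acetyl-3,5,6-trimethoxyphenyl 2,3,4,5-tetramethoxybenzoate | CC(=O)c1c(OC)cc(OC)c(OC)c1OC(=O)c1cc(OC)c(OC)c(OC)c1OC
F5 | step 5 | 1-(2-hydroxy-3,4,6-trimethoxyphenyl)-3-(2,3,4,5-tetramethoxyphenyl)propane-1,3-dione | COc1cc(C(=O)CC(=O)c2c(OC)cc(OC)c(OC)c2O)c(OC)c(OC)c1OC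
F6 | step 4 | 2-acetyl-5-methoxy-1,4-phenylene bis(2,3,4,5-tetramethoxybenzoate) | CC(=O)c1cc(OC(=O)c2cc(OC)c(OC)c(OC)c2OC)c(OC)cc1OC(=O)c1cc(OC)c(OC)c(OC)c1OC
F7 | step 4 | 4-hydroxy-2-methoxy-5-[3-oxo-3-(2,3,4,5-tetramethoxyphenyl)propanoyl]phenyl 2,3,4,5-tetramethoxybenzoate | COc1cc(C(=O)CC(=O)c2cc(OC(=O)c3cc(OC)c(OC)c(OC)c3OC)c(OC)cc2O)c(OC)c(OC)c1OC
F8 | step 6 | 7-methoxy-2-(2,3,4,5-tetramethoxyphenyl)-4H-chromene-4,5,8-trione | COC1=CC(=O)c2c(oc(-c3cc(OC)c(OC)c(OC)c3OC)cc2=O)C1=O
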